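**Strategy**

Ring C is disconnected at the O1–C8a bond. In ring A, C5 and C8a are equivalent oxygen-bearing carbons on either side of C4a, the carbon that carries the C4 carbonyl, so either can be converted into an aryl triflate and made the electrophile, while the oxygen already attached to the stereogenic benzylic carbon C2 is the nucleophile. One palladium-catalysed intramolecular C–O coupling therefore closes the pyran ring without breaking the C2–O bond, and the configuration set earlier by asymmetric ketone reduction is kept. The precursor is an open-chain 1,3-diarylpropane-1,3-diol derivative: free (S)-C2 hydroxyl, C4 oxygen as a triisopropylsilyl ether, phenols as MOM ethers, both prenyl groups present, C8a as triflate.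

Key step: step 8

**Remarks on the chemistry (assumptions)**

- The target is read as the (2S)-flavanone.
- C4 is carried as a mixture of epimers from step 5 to step 9, because it ends as the carbonyl.
- The C4 oxygen is masked as a triisopropylsilyl ether and not as a smaller silyl ether. In the ring closure a free hydroxyl sits 1,3 to this silyl ether under hot carbonate, and a small silyl group could move from the crowded O4 to the open O2 and cap the nucleophile.
- LDA, the oxazaborolidine, catecholborane and the phosphine are bought.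

**Route**

Step 1
Reactants: 1 2,4,6-trihydroxybenzaldehyde; 2 prenyl bromide
Product: 3 2,4,6-trihydroxy-3,5-bis(3-methylbut-2-enyl)benzaldehyde
Conditions: 2 (2.1 equiv), 10% aq KOH, 0 °C → rt; cold dilute HCl, chromatography
Reagents that add atoms: none
Why: In water the phloroglucinol-type phenoxide is alkylated at its ring carbons rather than at its solvated oxygens, so two SN2 C-prenylations at the only free positions C3 and C5 should give the symmetric diprenyl aldehyde (C-alkylation of an acylphloroglucinol), to be separated from mono- and over-alkylated material.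

Step 2
Reactants: 3 2,4,6-trihydroxy-3,5-bis(3-methylbut-2-enyl)benzaldehyde
Product: 4 2-hydroxy-4,6-bis(methoxymethoxy)-3,5-bis(3-methylbut-2-enyl)benzaldehyde
Conditions: MOMCl (2.2 equiv), i-Pr2NEt, CH2Cl2, 0 °C → rt
Reagents that add atoms: chloromethyl methyl ether (MOMCl), COCCl
Why: Williamson-type O-alkylation takes the para hydroxyl and one of the two equivalent ortho hydroxyls, while the remaining ortho hydroxyl stays locked in a hydrogen bond to the aldehyde and is left free for the triflate.

Step 3
Reactants: 4 2-hydroxy-4,6-bis(methoxymethoxy)-3,5-bis(3-methylbut-2-enyl)benzaldehyde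
Product: 5 2-formyl-3,5-bis(methoxymethoxy)-4,6-bis(3-methylbut-2-enyl)phenyl trifluoromethanesulfonate
Conditions: Tf2O, pyridine, CH2Cl2, −20 → 0 °C
Reagents that add atoms: trifluoromethanesulfonic anhydride (Tf2O), O=S(=O)(OS(=O)(=O)C(F)(F)F)C(F)(F)F
Why: O-Sulfonylation of the single free phenol with the small, highly reactive anhydride under pyridine buffering turns the future C8a oxygen into a leaving group while MOM ethers and prenyl groups are untouched.

Step 4
Reactants: 6 3',5'-dihydroxyacetophenone
Product: 7 3',5'-bis(methoxymethoxy)acetophenone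
Conditions: MOMCl (2.5 equiv), i-Pr2NEt, CH2Cl2, 0 °C → rt
Reagents that add atoms: chloromethyl methyl ether (MOMCl), COCCl
Why: Standard O-alkylation of both unhindered phenols gives a ketone whose only acidic hydrogens are those of the methyl group.

Step 5
Reactants: 5 2-formyl-3,5-bis(methoxymethoxy)-4,6-bis(3-methylbut-2-enyl)phenyl trifluoromethanesulfonate; 7 3',5'-bis(methoxymethoxy)acetophenone
Product: 9 racemic β-hydroxy ketone 2-{3-[3,5-bis(methoxymethoxy)phenyl]-1-hydroxy-3-oxopropyl}-3,5-bis(methoxymethoxy)-4,6-bis(3-methylbut-2-enyl)phenyl trifluoromethanesulfonate, via lithium enolate 8 (not isolated)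
Conditions: 7, LDA, THF, −78 °C; then 5, −78 °C; AcOH quench at −78 °C
Reagents that add atoms: none
Why: Lithium enolate aldol addition, in which the preformed kinetic enolate adds at −78 °C to the non-enolisable aldehyde faster than it can attack the sulfonate and a cold acidic quench should prevent retro-aldol cleavage and dehydration, the new carbinol centre (C4 of the target) being made racemic on purpose because it is oxidised later.

Step 6
Reactants: 9 racemic β-hydroxy ketone
Product: 10 racemic 2-{3-[3,5-bis(methoxymethoxy)phenyl]-3-oxo-1-(triisopropylsilyloxy)propyl}-3,5-bis(methoxymethoxy)-4,6-bis(3-methylbut-2-enyl)phenyl trifluoromethanesulfonate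
Conditions: TIPSOTf, 2,6-lutidine, CH2Cl2, −40 → 0 °C
Reagents that add atoms: triisopropylsilyl trifluoromethanesulfonate (TIPSOTf), CC(C)[Si](OS(=O)(=O)C(F)(F)F)(C(C)C)C(C)C
Why: Silyl triflate silylation of the hindered benzylic alcohol under lutidine buffering at low temperature should spare the MOM acetals and the acid-labile benzylic position, and the bulky silyl group is chosen because it resists the O-to-O shift toward the C2 oxygen that would threaten step 8.

Step 7
Reactants: 10 racemic β-silyloxy ketone
Product: 12 2-{(3S)-3-[3,5-bis(methoxymethoxy)phenyl]-3-hydroxy-1-(triisopropylsilyloxy)propyl}-3,5-bis(methoxymethoxy)-4,6-bis(3-methylbut-2-enyl)phenyl trifluoromethanesulfonate (both C1 epimers), via catecholboronate ester 11 (not isolated)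
Conditions: (R)-2-methyl-CBS-oxazaborolidine (0.2 equiv), catecholborane (2 equiv), toluene, −78 → −40 °C; then pH 7 buffer
Reagents that add atoms: none
Why: Corey–Bakshi–Shibata reduction, in which the (R)-oxazaborolidine binds the ketone with the aryl group as the large flank and delivers hydride to the face that gives the (S)-benzylic carbinol under catalyst control whatever the remote C4 configuration, catecholborane at low temperature being used because it should not hydroborate the prenyl alkenes.

Step 8
Reactants: 12 (3S)-hydroxy silyl ether triflate (both C1 epimers)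
Product: 13 (2S)-4-(triisopropylsilyloxy)-5,7-bis(methoxymethoxy)-2-[3,5-bis(methoxymethoxy)phenyl]-6,8-bis(3-methylbut-2-enyl)chroman (both C4 epimers)
Conditions: Pd(OAc)2 (10 mol%), t-BuBrettPhos (15 mol%), Cs2CO3 (2 equiv), 4 Å MS, degassed toluene, 80 °C
Reagents that add atoms: none
Why: Zerovalent palladium, generated in situ from Pd(OAc)2 and carried by the bulky electron-rich biarylphosphine, inserts into the C8a–OTf bond, carbonate-assisted exchange of triflate for the C2 alkoxide gives a seven-membered oxapalladacycle, and C–O reductive elimination forms O1–C8a and releases the chroman. The closest known reaction type is the intramolecular palladium-catalysed etherification of aryl halides and sulfonates by secondary alcohols (Buchwald–Hartwig C–O coupling), an established way to chromans. Ring C closes in a 6-exo sense, the oxygen attacking the ipso carbon while the departing group lies outside the new ring. No stereocentre is formed and the C2–O bond is never broken, so the S configuration from step 7 is carried through with retention, and both C4 epimers are expected to cyclise and to converge in step 10. The step needs reductive elimination to outrun β-hydride elimination from the secondary palladium alkoxide and S–O cleavage of the hindered triflate, which the large ligand and dry carbonate in a non-polar solvent are chosen to secure, while the substrate removes the other hazards: the triisopropylsilyl ether at O4 should not migrate to O2, no enolisable β-aryloxy ketone is exposed to base, and the C5/C8a equivalence of ring A means that no regiochemical choice exists.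

Step 9
Reactants: 13 (2S)-4-silyloxychroman (both C4 epimers)
Product: 14 (2S)-5,7-bis(methoxymethoxy)-2-[3,5-bis(methoxymethoxy)phenyl]-6,8-bis(3-methylbut-2-enyl)chroman-4-ol (both C4 epimers)
Conditions: Bu4NF, THF, rt → 40 °C; H2O work-up
Reagents that add atoms: none
Why: Fluoride-induced desilylation driven by the strong Si–F bond frees the C4 hydroxyl at a stage where no carbonyl is present, so the basic reagent cannot open ring C or touch C2.

Step 10
Reactants: 14 (2S)-chroman-4-ol (both C4 epimers)
Product: 15 (2S)-5,7-bis(methoxymethoxy)-2-[3,5-bis(methoxymethoxy)phenyl]-6,8-bis(3-methylbut-2-enyl)chroman-4-one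
Conditions: Dess–Martin periodinane, NaHCO3, CH2Cl2, 0 °C → rt
Reagents that add atoms: none
Why: Dess–Martin oxidation of the benzylic secondary alcohol under bicarbonate buffering converges both C4 epimers on the ketone, without acid that could ionise the electron-rich flavan-4-ol and without base that could open the flavanone by retro-oxa-Michael reaction.

Step 11
Reactants: 15 (2S)-tetrakis-MOM flavanone
Product: 16 (2S)-5,7-dihydroxy-2-(3,5-dihydroxyphenyl)-6,8-bis(3-methylbut-2-enyl)chroman-4-one (CID26213315)
Conditions: HCl (about 1 M in MeOH), rt → 40 °C, stopped at full conversion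
Reagents that add atoms: none
Why: Acid-catalysed acetal methanolysis removes all four MOM groups as dimethoxymethane, and dilute acid near room temperature is expected to leave the prenyl double bonds and the C2 stereocentre intact, since opening of the flavanone ring needs base.

**Compound list**

1 | 2,4,6-trihydroxybenzaldehyde | O=Cc1c(O)cc(O)cc1O | starting material
2 | prenyl bromide (1-bromo-3-methylbut-2-ene) | CC(C)=CCBr | starting material
3 | 2,4,6-trihydroxy-3,5-bis(3-methylbut-2-enyl)benzaldehyde | O=Cc1c(O)c(CC=C(C)C)c(O)c(CC=C(C)C)c1O | intermediate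
4 | 2-hydroxy-4,6-bis(methoxymethoxy)-3,5-bis(3-methylbut-2-enyl)benzaldehyde | O=Cc1c(O)c(CC=C(C)C)c(OCOC)c(CC=C(C)C)c1OCOC | intermediate
5 | 2-formyl-3,5-bis(methoxymethoxy)-4,6-bis(3-methylbut-2-enyl)phenyl trifluoromethanesulfonate | O=Cc1c(OS(=O)(=O)C(F)(F)F)c(CC=C(C)C)c(OCOC)c(CC=C(C)C)c1OCOC | intermediate
6 | 3',5'-dihydroxyacetophenone | CC(=O)c1cc(O)cc(O)c1 | starting material
7 | 3',5'-bis(methoxymethoxy)acetophenone | CC(=O)c1cc(OCOC)cc(OCOC)c1 | intermediate
8 | lithium 1-[3,5-bis(methoxymethoxy)phenyl]ethenolate (not isolated) | [Li]OC(=C)c1cc(OCOC)cc(OCOC)c1 | intermediate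
9 | racemic 2-{3-[3,5-bis(methoxymethoxy)phenyl]-1-hydroxy-3-oxopropyl}-3,5-bis(methoxymethoxy)-4,6-bis(3-methylbut-2-enyl)phenyl trifluoromethanesulfonate | CC(C)=CCc1c(OCOC)c(CC=C(C)C)c(OS(=O)(=O)C(F)(F)F)c(c1OCOC)C(O)CC(=O)c1cc(OCOC)cc(OCOC)c1 | intermediate
10 | racemic 2-{3-[3,5-bis(methoxymethoxy)phenyl]-3-oxo-1-(triisopropylsilyloxy)propyl}-3,5-bis(methoxymethoxy)-4,6-bis(3-methylbut-2-enyl)phenyl trifluoromethanesulfonate | CC(C)=CCc1c(OCOC)c(CC=C(C)C)c(OS(=O)(=O)C(F)(F)F)c(c1OCOC)C(O[Si](C(C)C)(C(C)C)C(C)C)CC(=O)c1cc(OCOC)cc(OCOC)c1 | intermediate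
11 | 2-{(3S)-3-(1,3,2-benzodioxaborol-2-yloxy)-3-[3,5-bis(methoxymethoxy)phenyl]-1-(triisopropylsilyloxy)propyl}-3,5-bis(methoxymethoxy)-4,6-bis(3-methylbut-2-enyl)phenyl trifluoromethanesulfonate, both C1 epimers (not isolated) | CC(C)=CCc1c(OCOC)c(CC=C(C)C)c(OS(=O)(=O)C(F)(F)F)c(c1OCOC)C(O[Si](C(C)C)(C(C)C)C(C)C)C[C@@H](c1cc(OCOC)cc(OCOC)c1)OB1Oc2ccccc2O1 | intermediate
12 | 2-{(3S)-3-[3,5-bis(methoxymethoxy)phenyl]-3-hydroxy-1-(triisopropylsilyloxy)propyl}-3,5-bis(methoxymethoxy)-4,6-bis(3-methylbut-2-enyl)phenyl trifluoromethanesulfonate, both C1 epimers (chain C1 = C4 of the target) | CC(C)=CCc1c(OCOC)c(CC=C(C)C)c(OS(=O)(=O)C(F)(F)F)c(c1OCOC)C(O[Si](C(C)C)(C(C)C)C(C)C)C[C@@H](c1cc(OCOC)cc(OCOC)c1)O | intermediate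
13 | (2S)-4-(triisopropylsilyloxy)-5,7-bis(methoxymethoxy)-2-[3,5-bis(methoxymethoxy)phenyl]-6,8-bis(3-methylbut-2-enyl)chroman, both C4 epimers | CC(C)=CCc1c(OCOC)c(CC=C(C)C)c2c(c1OCOC)C(O[Si](C(C)C)(C(C)C)C(C)C)C[C@@H](c1cc(OCOC)cc(OCOC)c1)O2 | intermediate
14 | (2S)-5,7-bis(methoxymethoxy)-2-[3,5-bis(methoxymethoxy)phenyl]-6,8-bis(3-methylbut-2-enyl)chroman-4-ol, both C4 epimers | CC(C)=CCc1c(OCOC)c(CC=C(C)C)c2c(c1OCOC)C(O)C[C@@H](c1cc(OCOC)cc(OCOC)c1)O2 | intermediate
15 | (2S)-5,7-bis(methoxymethoxy)-2-[3,5-bis(methoxymethoxy)phenyl]-6,8-bis(3-methylbut-2-enyl)chroman-4-one | CC(C)=CCc1c(OCOC)c(CC=C(C)C)c2c(c1OCOC)C(=O)C[C@@H](c1cc(OCOC)cc(OCOC)c1)O2 | intermediate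
16 | (2S)-5,7-dihydroxy-2-(3,5-dihydroxyphenyl)-6,8-bis(3-methylbut-2-enyl)chroman-4-one (CID26213315) | CC(C)=CCc1c(O)c(CC=C(C)C)c2c(c1O)C(=O)C[C@@H](c1cc(O)cc(O)c1)O2 | target

**Step count and risks**

Total step count: 11. Longest linear sequence: 10 steps (steps 1–3 and 5–11, from 1 to 16); step 4 prepares the second fragment.

Steps most likely to fail:

1. Step 8 (key step). Oxidative addition into the C–OTf bond flanked by two ortho substituents may be slow. Carbonate-induced S–O cleavage of the triflate, or β-hydride elimination from the palladium alkoxide followed by hydrodetriflation, could then overtake C–O reductive elimination. The fallback exchanges the roles of the two partners and forms the C2–O bond with inversion. It sets out from ketone 10. Reduction with the enantiomeric (S)-2-methyl-CBS-oxazaborolidine and catecholborane, under the conditions of step 7, should give through the (3R)-catecholboronate ester F1 the (3R)-carbinol triflate F2. Cleavage of the aryl triflate with Et4NOH in dioxane at room temperature should free the phenol and give the (3R)-carbinol phenol F3. Mitsunobu cyclisation (PPh3, DIAD, THF, 0 °C) then displaces the activated benzylic oxygen by the phenol with inversion. The fallback comes back to the route at 13 with the (2S) configuration.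

2. Step 1. The ambident phloroglucinol anion may be alkylated at oxygen, stop at the mono-prenyl stage or take a second prenyl group at an already substituted carbon with loss of aromaticity, which would make the diprenyl aldehyde a minor component that is hard to purify. The fallback replaces direct alkylation by halogenation and cross-coupling and sets out from 1. Selective protection (MOMCl 2.2 equiv, i-Pr2NEt, CH2Cl2) should give 2-hydroxy-4,6-bis(methoxymethoxy)benzaldehyde F4. Iodination of the two remaining ring positions (N-iodosuccinimide 2.2 equiv, DMF, 0 °C → rt) should give 2-hydroxy-3,5-diiodo-4,6-bis(methoxymethoxy)benzaldehyde F5. Double Stille coupling with tributyl(3-methylbut-2-enyl)stannane (Pd(PPh3)4, DMF, 90 °C) installs both prenyl groups. The fallback comes back to the route at 4, so that step 2 is no longer needed.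

3. Step 5. The crowded lithium aldolate may revert to its components on warming, lose water during the quench to give the enone, or the basic enolate may attack the sulfonate ester. The fallback replaces the stoichiometric lithium aldolate by a silyl-capped adduct and sets out from 7. Its lithium enolate 8 is trapped with Me3SiCl (THF, −78 °C) to give the trimethylsilyl enol ether F6. A Lewis-base-catalysed Mukaiyama aldol addition to aldehyde 5 (LiOAc 10 mol%, DMF, −45 → 0 °C) should deliver the O-trimethylsilyl aldol adduct F7, in which the new oxygen is silylated as it forms and cannot trigger retro-aldol cleavage. Brief treatment with citric acid in MeOH at 0 °C removes the trimethylsilyl group. The fallback comes back to the route at 9.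

**Further compounds**

F1 | step 8 | 2-{(3R)-3-(1,3,2-benzodioxaborol-2-yloxy)-3-[3,5-bis(methoxymethoxy)phenyl]-1-(triisopropylsilyloxy)propyl}-3,5-bis(methoxymethoxy)-4,6-bis(3-methylbut-2-enyl)phenyl trifluoromethanesulfonate, both C1 epimers (not isolated) | CC(C)=CCc1c(OCOC)c(CC=C(C)C)c(OS(=O)(=O)C(F)(F)F)c(c1OCOC)C(O[Si](C(C)C)(C(C)C)C(C)C)C[C@H](c1cc(OCOC)cc(OCOC)c1)OB1Oc2ccccc2O1
F2 | step 8 | 2-{(3R)-3-[3,5-bis(methoxymethoxy)phenyl]-3-hydroxy-1-(triisopropylsilyloxy)propyl}-3,5-bis(methoxymethoxy)-4,6-bis(3-methylbut-2-enyl)phenyl trifluoromethanesulfonate, both C1 epimers | CC(C)=CCc1c(OCOC)c(CC=C(C)C)c(OS(=O)(=O)C(F)(F)F)c(c1OCOC)C(O[Si](C(C)C)(C(C)C)C(C)C)C[C@H](c1cc(OCOC)cc(OCOC)c1)O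
F3 | step 8 | 2-{(3R)-3-[3,5-bis(methoxymethoxy)phenyl]-3-hydroxy-1-(triisopropylsilyloxy)propyl}-3,5-bis(methoxymethoxy)-4,6-bis(3-methylbut-2-enyl)phenol, both C1 epimers | CC(C)=CCc1c(OCOC)c(CC=C(C)C)c(O)c(c1OCOC)C(O[Si](C(C)C)(C(C)C)C(C)C)C[C@H](c1cc(OCOC)cc(OCOC)c1)O
F4 | step 1 | 2-hydroxy-4,6-bis(methoxymethoxy)benzaldehyde | O=Cc1c(O)cc(OCOC)cc1OCOC
F5 | step 1 | 2-hydroxy-3,5-diiodo-4,6-bis(methoxymethoxy)benzaldehyde | O=Cc1c(O)c(I)c(OCOC)c(I)c1OCOC
F6 | step 5 | {1-[3,5-bis(methoxymethoxy)phenyl]ethenyloxy}trimethylsilane | C=C(O[Si](C)(C)C)c1cc(OCOC)cc(OCOC)c1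
F7 | step 5 | racemic 2-{3-[3,5-bis(methoxymethoxy)phenyl]-3-oxo-1-(trimethylsilyloxy)propyl}-3,5-bis(methoxymethoxy)-4,6-bis(3-methylbut-2-enyl)phenyl trifluoromethanesulfonate | CC(C)=CCc1c(OCOC)c(CC=C(C)C)c(OS(=O)(=O)C(F)(F)F)c(c1OCOC)C(O[Si](C)(C)C)CC(=O)c1cc(OCOC)cc(OCOC)c1
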